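A small charge of Xa goes into the ash flask, and with it a third of the Xc of the earlier runs; you want to know how much Xp it holds at the end.

| flask | Xa | Xc | time |
|---|---|---|---|
| birch | 0.0800 M | 1.60 × 10⁻⁴ M |  |
| elm | 0.240 M | 1.60 × 10⁻⁴ M |  |
| ash | 0.0400 M | 5.30 × 10⁻⁵ M | 14 h |

- birch run (time / h: [Xp] / M): 0.62: 0.0064; 1.9: 0.0142; 3.6: 0.0214; 5.7: 0.0260; 8.2: 0.0296; 11: 0.0313; 14: 0.0326
- elm run (time / h: [Xp] / M): 0.62: 0.0161; 1.9: 0.0354; 3.6: 0.0505; 5.7: 0.0601; 8.2: 0.0653; 11: 0.0691; 14: 0.0702

(scatter of a reading: 6 × 10⁻⁴ M)

1. order of the initial rate in [Xa], near the charge of the birch run, the rate being that where two percent of its Xa are Xp (one fixed amount of Xp, the same in the runs compared)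
2. Xp in the ash run at 14 h, as a share of the Xa charged

- Overall: Xa -> Xp, with Xc as catalyst.
- Constant volume, constant temperature.
- An order is taken over about fifteen percent of the charge, up and down.

**Loss number.** Both runs level off short of their charge, so read each last reading as Xa dividing between Xp and other routes. Xa lost per Xa turned into Xp is then 1.45 in the birch run and 2.42 in the elm run, larger at the larger charge. A straight line through these gives 1.21 at the ash charge with the [Xc] of those runs. If the catalysed rate goes with [Xc], multiply by the ratio of [Xc] to reach 3.66: this is the ash loss number, Xa lost per Xa turned into Xp, whose inverse is the selectivity factor. Your reckoning for the share of Xp in ash is then 21.5%.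

**One number?** The birch readings still rose by 1.30 mM between 11 h and 14 h, against a scatter of 6 × 10⁻⁴ M on each, so the last reading of birch may stand a little short of its final level; and both runs hold the same [Xc], so the scaling stays untested. Early on, the share of charge made at 0.62 h is 8.00% in birch and 6.71% in elm, so take the order in [Xa] as about 1.

**The result.** The forecast gave 1 and 23%, above your share, noting “Catalyst order is untested.” The simulation gives 1.0 and 29.6%.

    2 Xc ⇌ Xc2, settled at all times (79700 /M)
    Xc + Xa → Xp + Xc (4644 /M/h)
    2 Xa → L (0.9972 /M/h)
    Xa → E (0.1174 /h)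

**In ash.** Throughout the ash run, free [Xc] stood at 0.0154 mM against 0.0287 mM in birch, so 71.0% of the Xc charged to ash was bound in Xc2. The catalysed step ran on that free Xc beside the steps to L and E, so with this ratio the loss number becomes 2.27, a share of 30.6%, and the ash flask held 29.6% at 14 h.

The numbers in the tables stem from a simulated flask for substances that don't exist, and the scatter is random.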